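Ring C is disconnected at O1–C2 and C3–C4. Since C4, C3 and C2 all bear oxygen, this three-carbon unit travels as a 4-alkoxyisoxazole, a masked 2-alkoxy-1,3-diketone. C4a of ring A sits between the C5 and C8a oxygens, so a nitrile oxide on the C4 carbon is di-ortho-substituted and persistent. Its (3+2) cycloaddition to the pyrrolidine enamine of a ring B 2-(methoxymethoxy)acetophenone joins C4 to C3 and ties the oxide oxygen provisionally to C2 in one operation; loss of pyrrolidine aromatises the ring. Benzyl ethers cover the four phenols and MOM groups mark O3 and the C8a oxygen, so N–O cleavage and acid give a flavonol whose only free hydroxyl, at C3, is sulfated before hydrogenolysis.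

Key step: step 9

Assumption: the target is drawn as the free hydrogen sulfate, so 19 and 20 are written in that form; 19 would be handled as its triethylammonium salt and the acid form of 20 released on an acid-form resin at the very end (the target has no stereocentre).

Step 1
Reactants: 1 3,4,5-tris(benzyloxy)benzaldehyde
Product: 3 3,4,5-tris(benzyloxy)phenol, via aryl formate 2 (not isolated)
Conditions: mCPBA, CH2Cl2, 0 °C to rt; aq. Na2S2O3/NaHCO3 wash; then K2CO3 (cat.), MeOH, rt
Reagents that add atoms: mCPBA, O=C(OO)c1cccc(Cl)c1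
Why: Baeyer–Villiger (Dakin-type) oxidation, in which the electron-rich aryl group of the Criegee adduct migrates in preference to hydride and the resulting formate is transesterified by methanolic carbonate while the benzyl ethers stay untouched.

Step 2
Reactants: 3 3,4,5-tris(benzyloxy)phenol
Product: 4 2,3,4-tris(benzyloxy)-6-hydroxybenzaldehyde
Conditions: MgCl2, Et3N, (CH2O)n, MeCN, reflux; dilute aq. HCl work-up
Reagents that add atoms: paraformaldehyde (as formaldehyde), C=O
Why: Magnesium-mediated ortho-formylation (Casnati–Skattebøl), in which the magnesium phenoxide delivers formaldehyde to the two free ring positions, which are equivalent, and a second formaldehyde oxidises the benzylic alkoxide to the salicylaldehyde.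

Step 3
Reactants: 4 2,3,4-tris(benzyloxy)-6-hydroxybenzaldehyde
Product: 5 2,3,4-tris(benzyloxy)-6-(methoxymethoxy)benzaldehyde
Conditions: MOMCl, iPr2NEt, CH2Cl2, 0 °C to rt
Reagents that add atoms: chloromethyl methyl ether, COCCl
Why: Williamson-type O-alkylation of the phenol gives the MOM acetal on the future O1 oxygen, chosen so that it later leaves in the same acid step as the O3 acetal.

Step 4
Reactants: 5 2,3,4-tris(benzyloxy)-6-(methoxymethoxy)benzaldehyde
Product: 6 (E)-2,3,4-tris(benzyloxy)-6-(methoxymethoxy)benzaldehyde oxime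
Conditions: NH2OH·HCl, NaOAc, EtOH–H2O, rt
Reagents that add atoms: hydroxylamine hydrochloride, NO.Cl
Why: Oxime condensation under acetate buffer is mild enough for the MOM acetal, and the less crowded E isomer is expected although either isomer would serve in the next step.

Step 5
Reactants: 6 (E)-2,3,4-tris(benzyloxy)-6-(methoxymethoxy)benzaldehyde oxime
Product: 7 2,3,4-tris(benzyloxy)-6-(methoxymethoxy)benzonitrile oxide
Conditions: PhI(OAc)2, CF3CO2H (cat.), MeOH, 0 °C; cold aq. NaHCO3 work-up, isolated and kept cold
Reagents that add atoms: none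
Why: Oxidative dehydrogenation of the aldoxime by a hypervalent iodine reagent (ligand exchange at iodine, then loss of iodobenzene and acetic acid) avoids the ring chlorination that N-chlorosuccinimide would cause on this electron-rich arene, and the two flanking oxygens block furoxan dimerisation so the dipole can be isolated.

Step 6
Reactants: 8 2-bromo-1-[4-(benzyloxy)phenyl]ethanone
Product: 10 1-[4-(benzyloxy)phenyl]-2-hydroxyethanone, via formate ester 9 (not isolated)
Conditions: HCO2Na, EtOH–H2O, reflux
Reagents that add atoms: sodium formate, [Na+].[O-]C=O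
Why: SN2 displacement of the phenacyl bromide by formate followed by solvolysis of the formate ester in the same flask is the mild hydrolysis that avoids the aldol and Favorskii chemistry of hydroxide.

Step 7
Reactants: 10 1-[4-(benzyloxy)phenyl]-2-hydroxyethanone
Product: 11 1-[4-(benzyloxy)phenyl]-2-(methoxymethoxy)ethanone
Conditions: MOMCl, iPr2NEt, CH2Cl2, 0 °C to rt
Reagents that add atoms: chloromethyl methyl ether, COCCl
Why: MOM ether formation on the primary ketol caps the oxygen that becomes O3 and blocks the Heyns-type rearrangement that a free α-hydroxy ketone would undergo with a secondary amine.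

Step 8
Reactants: 11 1-[4-(benzyloxy)phenyl]-2-(methoxymethoxy)ethanone; 12 pyrrolidine
Product: 13 1-{(E)-1-[4-(benzyloxy)phenyl]-2-(methoxymethoxy)ethenyl}pyrrolidine
Conditions: pyrrolidine (excess), pTsOH·H2O (cat.), toluene, reflux, Dean–Stark; evaporate and strip with toluene under vacuum, use crude under argon
Reagents that add atoms: none
Why: Enamine condensation with azeotropic removal of water, in which the only acid present is pyrrolidinium tosylate so the acetal survives, and allylic strain between the pyrrolidine ring and the alkoxy group should favour the E isomer although either geometry leads to the same isoxazole.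

Step 9
Reactants: 7 2,3,4-tris(benzyloxy)-6-(methoxymethoxy)benzonitrile oxide; 13 1-{(E)-1-[4-(benzyloxy)phenyl]-2-(methoxymethoxy)ethenyl}pyrrolidine
Product: 15 5-[4-(benzyloxy)phenyl]-4-(methoxymethoxy)-3-[2,3,4-tris(benzyloxy)-6-(methoxymethoxy)phenyl]isoxazole, via 5-pyrrolidinylisoxazoline 14 (not isolated)
Conditions: 13 (1.5 equiv, pyrrolidine-free), toluene, rt to 40 °C; then AcOH, 40 °C
Reagents that add atoms: none
Why: In a concerted but asynchronous 1,3-dipolar (3+2) cycloaddition the electrophilic nitrile oxide carbon (future C4) bonds to the nucleophilic enamine β-carbon (future C3) slightly ahead of bond formation between the oxide oxygen and the aminated carbon (future C2). The closest known reaction type is the regiospecific addition of aryl nitrile oxides to ketone enamines, which gives 5-amino-2-isoxazolines that aromatise by loss of the amine. The five-membered ring therefore closes in the cycloaddition itself, suprafacially on both partners, and acetic acid then ionises the N,O-acetal carbon of 14 so that pyrrolidine leaves and the adjacent ring proton is lost. The two stereocentres of 14 are destroyed in this elimination, so no stereocontrol is needed. The selectivity required is regiochemical, and the enamine polarisation secures it, because nitrogen donation makes the alkoxy-bearing carbon the nucleophile despite its oxygen substituent. Dimerisation of the dipole is suppressed by the C5 and C8a oxygens that flank it, and the enamine is used in excess and freed of pyrrolidine so that amine addition to the nitrile oxide does not compete.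

Step 10
Reactants: 15 5-[4-(benzyloxy)phenyl]-4-(methoxymethoxy)-3-[2,3,4-tris(benzyloxy)-6-(methoxymethoxy)phenyl]isoxazole
Product: 16 (2E)-3-amino-1-[4-(benzyloxy)phenyl]-2-(methoxymethoxy)-3-[2,3,4-tris(benzyloxy)-6-(methoxymethoxy)phenyl]prop-2-en-1-one
Conditions: Mo(CO)6, MeCN–H2O, 80 °C; filter through Celite and a short silica pad
Reagents that add atoms: none
Why: Reductive N–O cleavage of the isoxazole by zerovalent molybdenum in wet acetonitrile (coordination at nitrogen, electron transfer, protonation by water) gives the hydrogen-bonded vinylogous amide without touching benzyl ethers or acetals, which catalytic hydrogenation would not guarantee.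

Step 11
Reactants: 16 (2E)-3-amino-1-[4-(benzyloxy)phenyl]-2-(methoxymethoxy)-3-[2,3,4-tris(benzyloxy)-6-(methoxymethoxy)phenyl]prop-2-en-1-one
Product: 18 5,6,7-tris(benzyloxy)-2-[4-(benzyloxy)phenyl]-3-hydroxy-4H-chromen-4-one, via 2-alkoxy-1,3-diketone 17 (not isolated)
Conditions: 2 M aq. HCl, THF–MeOH, rt, then 50 °C
Reagents that add atoms: water, O
Why: Acid hydrolysis of the vinylogous amide at room temperature unmasks diketone 17, warming then solvolyses both MOM acetals, and the freed C8a phenol adds to the ring B ketone and dehydrates (flavone cyclodehydration as in the Baker–Venkataraman endgame) while the four benzyl ethers stay in place.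

Step 12
Reactants: 18 5,6,7-tris(benzyloxy)-2-[4-(benzyloxy)phenyl]-3-hydroxy-4H-chromen-4-one
Product: 19 5,6,7-tris(benzyloxy)-2-[4-(benzyloxy)phenyl]-4-oxo-4H-chromen-3-yl hydrogen sulfate
Conditions: SO3·NEt3, Et3N, DMF, 60 °C
Reagents that add atoms: sulfur trioxide–triethylamine complex, CC[N+](CC)(CC)S(=O)(=O)[O-]
Why: O-Sulfonation of the only free hydroxyl with an amine–sulfur trioxide complex is regiochemically unambiguous because every phenol is benzylated and the C3 enol is acidic enough to react under amine buffering.

Step 13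
Reactants: 19 5,6,7-tris(benzyloxy)-2-[4-(benzyloxy)phenyl]-4-oxo-4H-chromen-3-yl hydrogen sulfate
Product: 20 5,6,7-trihydroxy-2-(4-hydroxyphenyl)-4-oxo-4H-chromen-3-yl hydrogen sulfate
Conditions: H2 (1 atm), 10% Pd/C, THF–MeOH, rt, under argon on work-up; then sulfonic acid resin (H+ form), H2O–MeOH, 0 °C; freeze-dry
Reagents that add atoms: none
Why: Heterogeneous catalytic hydrogenolysis cleaves the four benzyl ethers as toluene while the sulfate monoester anion and the pyranone double bond are inert at one atmosphere, and brief cold contact with an acid-form resin returns the free hydrogen sulfate.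

Compound list
1 | 3,4,5-tris(benzyloxy)benzaldehyde | O=Cc1cc(OCc2ccccc2)c(OCc2ccccc2)c(OCc2ccccc2)c1 | starting material
2 | 3,4,5-tris(benzyloxy)phenyl formate (formed in the flask, not isolated) | O=COc1cc(OCc2ccccc2)c(OCc2ccccc2)c(OCc2ccccc2)c1 | intermediate
3 | 3,4,5-tris(benzyloxy)phenol | Oc1cc(OCc2ccccc2)c(OCc2ccccc2)c(OCc2ccccc2)c1 | intermediate
4 | 2,3,4-tris(benzyloxy)-6-hydroxybenzaldehyde | O=Cc1c(O)cc(OCc2ccccc2)c(OCc2ccccc2)c1OCc1ccccc1 | intermediate
5 | 2,3,4-tris(benzyloxy)-6-(methoxymethoxy)benzaldehyde | O=Cc1c(OCOC)cc(OCc2ccccc2)c(OCc2ccccc2)c1OCc1ccccc1 | intermediate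
6 | (E)-2,3,4-tris(benzyloxy)-6-(methoxymethoxy)benzaldehyde oxime | O/N=C/c1c(OCOC)cc(OCc2ccccc2)c(OCc2ccccc2)c1OCc1ccccc1 | intermediate
7 | 2,3,4-tris(benzyloxy)-6-(methoxymethoxy)benzonitrile oxide | [O-][N+]#Cc1c(OCOC)cc(OCc2ccccc2)c(OCc2ccccc2)c1OCc1ccccc1 | intermediate
8 | 2-bromo-1-[4-(benzyloxy)phenyl]ethanone | O=C(CBr)c1ccc(OCc2ccccc2)cc1 | starting material
9 | 2-[4-(benzyloxy)phenyl]-2-oxoethyl formate (formed in the flask, not isolated) | O=COCC(=O)c1ccc(OCc2ccccc2)cc1 | intermediate
10 | 1-[4-(benzyloxy)phenyl]-2-hydroxyethanone | O=C(CO)c1ccc(OCc2ccccc2)cc1 | intermediate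
11 | 1-[4-(benzyloxy)phenyl]-2-(methoxymethoxy)ethanone | COCOCC(=O)c1ccc(OCc2ccccc2)cc1 | intermediate
12 | pyrrolidine | C1CCNC1 | starting material
13 | 1-{(E)-1-[4-(benzyloxy)phenyl]-2-(methoxymethoxy)ethenyl}pyrrolidine | COCO/C=C(/N1CCCC1)c1ccc(OCc2ccccc2)cc1 | intermediate
14 | 5-[4-(benzyloxy)phenyl]-4-(methoxymethoxy)-5-(pyrrolidin-1-yl)-3-[2,3,4-tris(benzyloxy)-6-(methoxymethoxy)phenyl]-4,5-dihydroisoxazole, racemic, methoxymethoxy trans to pyrrolidinyl as expected from suprafacial addition to the E enamine, one enantiomer drawn (formed in the flask, not isolated) | COCO[C@H]1C(c2c(OCOC)cc(OCc3ccccc3)c(OCc3ccccc3)c2OCc2ccccc2)=NO[C@@]1(N1CCCC1)c1ccc(OCc2ccccc2)cc1 | intermediate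
15 | 5-[4-(benzyloxy)phenyl]-4-(methoxymethoxy)-3-[2,3,4-tris(benzyloxy)-6-(methoxymethoxy)phenyl]isoxazole | COCOc1c(-c2c(OCOC)cc(OCc3ccccc3)c(OCc3ccccc3)c2OCc2ccccc2)noc1-c1ccc(OCc2ccccc2)cc1 | intermediate
16 | (2E)-3-amino-1-[4-(benzyloxy)phenyl]-2-(methoxymethoxy)-3-[2,3,4-tris(benzyloxy)-6-(methoxymethoxy)phenyl]prop-2-en-1-one (amino group cis to the carbonyl, hydrogen-bonded) | COCO/C(C(=O)c1ccc(OCc2ccccc2)cc1)=C(/N)c1c(OCOC)cc(OCc2ccccc2)c(OCc2ccccc2)c1OCc1ccccc1 | intermediate
17 | 1-[4-(benzyloxy)phenyl]-2-(methoxymethoxy)-3-[2,3,4-tris(benzyloxy)-6-(methoxymethoxy)phenyl]propane-1,3-dione, racemic at the enolisable C2 (formed in the flask, not isolated) | COCOC(C(=O)c1ccc(OCc2ccccc2)cc1)C(=O)c1c(OCOC)cc(OCc2ccccc2)c(OCc2ccccc2)c1OCc1ccccc1 | intermediate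
18 | 5,6,7-tris(benzyloxy)-2-[4-(benzyloxy)phenyl]-3-hydroxy-4H-chromen-4-one | O=c1c(O)c(-c2ccc(OCc3ccccc3)cc2)oc2cc(OCc3ccccc3)c(OCc3ccccc3)c(OCc3ccccc3)c12 | intermediate
19 | 5,6,7-tris(benzyloxy)-2-[4-(benzyloxy)phenyl]-4-oxo-4H-chromen-3-yl hydrogen sulfate | O=c1c(OS(=O)(=O)O)c(-c2ccc(OCc3ccccc3)cc2)oc2cc(OCc3ccccc3)c(OCc3ccccc3)c(OCc3ccccc3)c12 | intermediate
20 | 5,6,7-trihydroxy-2-(4-hydroxyphenyl)-4-oxo-4H-chromen-3-yl hydrogen sulfate (6-hydroxykaempferol 3-sulfate) | O=c1c(OS(=O)(=O)O)c(-c2ccc(O)cc2)oc2cc(O)c(O)c(O)c12 | target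

Total step count: 13.
Longest linear sequence: 10 steps (steps 1–5, then 9–13); the ring B branch (steps 6–8) joins at step 9.

Steps most likely to fail

1. Step 9. The two ortho substituents shield the dipole and the enamine carbon that must bond is trisubstituted and oxygen-bearing. Cycloaddition may therefore be slow enough for thermal isomerisation of the nitrile oxide to the isocyanate, or capture of the dipole by liberated pyrrolidine, to overtake C–C bond formation. The fallback drops the dipole altogether; it sets out from aldehyde 5 and ketone 11 and comes back to the route at diketone 17. Ketone 11 would be deprotonated with LiN(iPr)2 in THF at −78 °C and the enolate added to aldehyde 5, giving the aldol 1-[4-(benzyloxy)phenyl]-3-hydroxy-2-(methoxymethoxy)-3-[2,3,4-tris(benzyloxy)-6-(methoxymethoxy)phenyl]propan-1-one F1 as a mixture of diastereomers. Oxidation of the benzylic alcohol with Dess–Martin periodinane buffered with NaHCO3 in CH2Cl2 should give 17 under neutral conditions that avoid retro-Claisen cleavage. Compound 17 is then taken through the acid treatment of step 11 to 18.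

2. Step 8. Condensation of the conjugated aryl ketone with pyrrolidine may stall before completion, and the moisture-sensitive enamine may revert to the ketone or lose its acetal while excess amine is stripped off. The fallback replaces the enamine by the enolate; it sets out from ketone 11, uses nitrile oxide 7, and comes back at isoxazole 15. The lithium enolate of 11 (LiN(iPr)2, THF, −78 to 0 °C) would be treated with 7. The enolate carbon attacks the nitrile oxide carbon and the oximate oxygen closes onto the ketone, giving 5-[4-(benzyloxy)phenyl]-4-(methoxymethoxy)-3-[2,3,4-tris(benzyloxy)-6-(methoxymethoxy)phenyl]-4,5-dihydroisoxazol-5-ol F2. Dehydration with Na2CO3 in aqueous MeOH at reflux should then give 15.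

3. Step 12. The C3 hydroxyl is hydrogen-bonded to the C4 carbonyl and flanked by the C2 aryl group, so it may react sluggishly with the amine–SO3 complex, and the ionic product may be partly hydrolysed or lost during purification. The fallback uses a protected sulfate; it sets out from flavonol 18 and comes back at target 20. Treatment of 18 with 2,2,2-trichloroethyl chlorosulfate, 4-(dimethylamino)pyridine and Et3N in THF would give the neutral, chromatographable diester 5,6,7-tris(benzyloxy)-2-[4-(benzyloxy)phenyl]-4-oxo-4H-chromen-3-yl 2,2,2-trichloroethyl sulfate F3. Pd/C with HCO2NH4 in MeOH should remove the benzyl ethers by transfer hydrogenolysis and the trichloroethyl group reductively in the same flask, giving the ammonium salt of 20, which is passed through the acid-form resin as in step 13.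

Further compounds
F1 | step 9 | 1-[4-(benzyloxy)phenyl]-3-hydroxy-2-(methoxymethoxy)-3-[2,3,4-tris(benzyloxy)-6-(methoxymethoxy)phenyl]propan-1-one (mixture of racemic diastereomers) | COCOC(C(=O)c1ccc(OCc2ccccc2)cc1)C(O)c1c(OCOC)cc(OCc2ccccc2)c(OCc2ccccc2)c1OCc1ccccc1
F2 | step 8 | 5-[4-(benzyloxy)phenyl]-4-(methoxymethoxy)-3-[2,3,4-tris(benzyloxy)-6-(methoxymethoxy)phenyl]-4,5-dihydroisoxazol-5-ol (mixture of racemic diastereomers) | COCOC1C(c2c(OCOC)cc(OCc3ccccc3)c(OCc3ccccc3)c2OCc2ccccc2)=NOC1(O)c1ccc(OCc2ccccc2)cc1
F3 | step 12 | 5,6,7-tris(benzyloxy)-2-[4-(benzyloxy)phenyl]-4-oxo-4H-chromen-3-yl 2,2,2-trichloroethyl sulfate | O=c1c(OS(=O)(=O)OCC(Cl)(Cl)Cl)c(-c2ccc(OCc3ccccc3)cc2)oc2cc(OCc3ccccc3)c(OCc3ccccc3)c(OCc3ccccc3)c12
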